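**Retrosynthetic overview**
- The target is luteolin (rings A, C, B) carrying ring D at C8. Ring D is a benzoic acid ring numbered C1 (CO2H), C2 (bonded to flavone C8), C3 and C4 (OH), C5 and C6 (CH). The last steps are BBr3 cleavage of five methyl ethers and saponification of a lactone between the C7 oxygen and the ring D carboxyl.
- Ring C comes from cyclodehydration of a 1,3-diketone built from a ring A acetophenone and 3,4-dimethoxybenzoyl chloride (ring B). The para methoxy group on the symmetric ring A forces the aryl group to C8.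
- Ring D is the feature the plan rests on: C2–C3–C4–C5 (aryl-bearing carbon, two oxygenated carbons, one CH) are the four carbons of a 1-aryl-2-methoxy-3-silyloxybutadiene, and C1 plus C6 are the alkyne carbons of methyl propiolate. A Diels–Alder reaction is followed by DDQ aromatisation.
- The diene comes from 5-methoxyresorcinol by bis-MOM protection, ortho-lithiation/formylation, Horner–Wadsworth–Emmons reaction with an α-methoxy β-keto phosphonate, and enol silylation.
- Order of rings: A (bought), D (steps 6 and 7), temporary lactone (step 9), C together with B (steps 11 and 12); the lactone is opened in step 14.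

Key step: step 6

Assumption: the target SMILES gives no descriptor for the axis between ring A and ring D, so the biaryl is made without axial control, and the target is taken as the open hydroxy acid; because a free ortho hydroxyl beside the ring D ester would be expected to lactonise anyway, the lactone is formed on purpose in step 9 and opened last.

**Route**

Step 1
Reactants: 1 5-methoxyresorcinol
Product: 2 1-methoxy-3,5-bis(methoxymethoxy)benzene
Conditions: MOMCl, i-Pr2NEt, CH2Cl2, 0 °C to rt
Reagents that add atoms: chloromethyl methyl ether (MOMCl), COCCl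
Why: Double O-alkylation (Williamson-type etherification with an α-chloro ether) of the two equivalent phenols should proceed readily under amine base and installs acetals that direct the lithiation of step 2 and can later be removed without touching the methyl ether.

Step 2
Reactants: 2 1-methoxy-3,5-bis(methoxymethoxy)benzene
Product: 4 4-methoxy-2,6-bis(methoxymethoxy)benzaldehyde, via aryllithium 3 (not isolated)
Conditions: n-BuLi, TMEDA, THF, 0 °C; DMF, 0 °C to rt; H2O
Reagents that add atoms: N,N-dimethylformamide, CN(C)C=O
Why: Directed ortho-metalation should occur at the carbon flanked by the two OMOM groups, the site best chelated by lithium, and formylation of the aryllithium with DMF then gives the symmetric aldehyde.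

Step 3
Reactants: 5 dimethyl (1-diazo-2-oxopropyl)phosphonate
Product: 6 dimethyl (1-methoxy-2-oxopropyl)phosphonate (racemic)
Conditions: MeOH, Rh2(OAc)4 (1 mol %), PhMe, 80 °C
Reagents that add atoms: methanol, CO
Why: Rhodium-carbenoid O–H insertion: Rh2(OAc)4 turns the diazo phosphonate into an electrophilic carbenoid that methanol traps at oxygen, and a proton shift gives the α-methoxy β-keto phosphonate, whose new stereocentre is racemic and disappears in step 4.

Step 4
Reactants: 4 4-methoxy-2,6-bis(methoxymethoxy)benzaldehyde; 6 dimethyl (1-methoxy-2-oxopropyl)phosphonate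
Product: 8 (Z)-3-methoxy-4-[4-methoxy-2,6-bis(methoxymethoxy)phenyl]but-3-en-2-one, via sodium phosphonate enolate 7 (not isolated)
Conditions: NaH, THF, 0 °C; then 4, rt to 60 °C
Reagents that add atoms: none
Why: Horner–Wadsworth–Emmons olefination with the stabilised phosphonate anion should give mainly the enone in which the bulky aryl group is trans to the acetyl group (Z by the sequence rule, aryl cis to OMe), the less crowded and thermodynamically preferred isomer, any E isomer being removed by chromatography.

Step 5
Reactants: 8 (Z)-3-methoxy-4-[4-methoxy-2,6-bis(methoxymethoxy)phenyl]but-3-en-2-one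
Product: 9 tert-butyl{[(3Z)-3-methoxy-4-(4-methoxy-2,6-bis(methoxymethoxy)phenyl)buta-1,3-dien-2-yl]oxy}dimethylsilane
Conditions: TBSOTf, Et3N, CH2Cl2, −78 to 0 °C
Reagents that add atoms: tert-butyldimethylsilyl trifluoromethanesulfonate (TBSOTf), CC(C)(C)[Si](C)(C)OS(=O)(=O)C(F)(F)F
Why: Enol silylation of the methyl ketone with a silyl triflate and amine base (soft enolisation) can only take place at the CH3 group, so the 2-silyloxydiene should form with the Z enol ether geometry untouched, the low temperature and excess amine sparing the MOM acetals.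

Step 6
Reactants: 9 tert-butyl{[(3Z)-3-methoxy-4-(4-methoxy-2,6-bis(methoxymethoxy)phenyl)buta-1,3-dien-2-yl]oxy}dimethylsilane; 10 methyl propiolate
Product: 11 methyl 4-[(tert-butyldimethylsilyl)oxy]-5-methoxy-6-[4-methoxy-2,6-bis(methoxymethoxy)phenyl]cyclohexa-1,4-diene-1-carboxylate (racemic)
Conditions: 10 (5 equiv), PhMe, 120 °C, sealed tube
Reagents that add atoms: none
Why: A thermal, concerted but asynchronous normal-electron-demand [4+2] cycloaddition between the electron-rich diene (HOMO) and the alkynoate (LUMO) is expected, the closest known reaction type being the Diels–Alder reaction of 2-silyloxy-1,3-dienes with propiolate esters. Ring D is closed in this one intermolecular [4+2] event as a cyclohexa-1,4-diene, the bonds C1–C2 and C5–C6 forming suprafacially on both partners. The only new stereocentre is the sp3 carbon C2 that bears the aryl group; it forms racemic, needs no control and is erased in step 7. The step needs regioselectivity: the unsubstituted CH2 terminus (C5), whose HOMO coefficient is raised by the 3-silyloxy group and the 1-aryl group and which is sterically free, should lead the bonding to the β-carbon of the propiolate (C6), so that the ester-bearing carbon C1 ends up on the aryl-bearing carbon C2, whereas the 2-methoxy group pulls the other way but acts on the hindered terminus. The Z geometry of the aryl enol ether keeps the bulky aryl group on the outside of the s-cis diene, which the cycloaddition requires.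

Step 7
Reactants: 11 methyl 4-[(tert-butyldimethylsilyl)oxy]-5-methoxy-6-[4-methoxy-2,6-bis(methoxymethoxy)phenyl]cyclohexa-1,4-diene-1-carboxylate
Product: 12 methyl 4-[(tert-butyldimethylsilyl)oxy]-3-methoxy-2-[4-methoxy-2,6-bis(methoxymethoxy)phenyl]benzoate
Conditions: DDQ, NaHCO3, PhMe, 0 °C to rt
Reagents that add atoms: none
Why: Dehydrogenative aromatisation: DDQ abstracts hydride from a doubly allylic position of the cyclohexa-1,4-diene and loss of a proton gives the benzoate, the bicarbonate buffer protecting the acetals from the acidic hydroquinone.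

Step 8
Reactants: 12 methyl 4-[(tert-butyldimethylsilyl)oxy]-3-methoxy-2-[4-methoxy-2,6-bis(methoxymethoxy)phenyl]benzoate
Product: 14 methyl 3,4-dimethoxy-2-[4-methoxy-2,6-bis(methoxymethoxy)phenyl]benzoate, via caesium phenoxide 13 (not isolated)
Conditions: CsF, MeI, DMF, rt
Reagents that add atoms: iodomethane, CI
Why: Fluoride-induced cleavage of the aryl silyl ether releases a phenoxide that is methylated in situ (Williamson ether synthesis), exchanging the base-labile silyl ether for a methyl ether that lasts until step 13.

Step 9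
Reactants: 14 methyl 3,4-dimethoxy-2-[4-methoxy-2,6-bis(methoxymethoxy)phenyl]benzoate
Product: 16 1-hydroxy-3,9,10-trimethoxy-6H-benzo[c]chromen-6-one, via diol methyl ester 15 (not isolated)
Conditions: HCl, MeOH, 50 °C; evaporate; TsOH·H2O (cat.), PhMe, 110 °C, MeOH distilled off
Reagents that add atoms: none
Why: Acid-catalysed acetal cleavage frees the two equivalent phenols, and acid-catalysed intramolecular transesterification (lactonisation) of either one onto the neighbouring methyl ester, driven by removal of methanol, should give the dibenzo-α-pyrone, which masks the carboxyl and the future C7 oxygen and leaves one phenol for the annulation.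

Step 10
Reactants: 16 1-hydroxy-3,9,10-trimethoxy-6H-benzo[c]chromen-6-one
Product: 18 2-acetyl-1-hydroxy-3,9,10-trimethoxy-6H-benzo[c]chromen-6-one, via difluoroboron chelate 17 (not isolated)
Conditions: Ac2O, BF3·OEt2, AcOH, 80 °C; then H2O/THF, 50 °C
Reagents that add atoms: acetic anhydride, CC(=O)OC(C)=O
Why: Friedel–Crafts acylation/Fries rearrangement under BF3 should place the acetyl group ortho to the free phenol, because only there is the ketone held as a six-membered O–B–O chelate, which hydrolyses to the hydrogen-bonded ortho-hydroxyacetophenone.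

Step 11
Reactants: 18 2-acetyl-1-hydroxy-3,9,10-trimethoxy-6H-benzo[c]chromen-6-one; 19 3,4-dimethoxybenzoyl chloride
Product: 21 1-(3,4-dimethoxyphenyl)-3-(1-hydroxy-3,9,10-trimethoxy-6-oxo-6H-benzo[c]chromen-2-yl)propane-1,3-dione, via dilithium dianion 20 (not isolated)
Conditions: LiN(SiMe3)2 (3.5 equiv), THF, −78 °C; then 19, −78 °C to rt; 1 M HCl
Reagents that add atoms: none
Why: Baker–Venkataraman-type aroylation: the phenoxide–enolate dianion formed with the non-nucleophilic amide base, which spares the lactone, is acylated by the aroyl chloride at carbon, or at oxygen followed by O-to-C acyl transfer, to give the 1,3-diketone.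

Step 12
Reactants: 21 1-(3,4-dimethoxyphenyl)-3-(1-hydroxy-3,9,10-trimethoxy-6-oxo-6H-benzo[c]chromen-2-yl)propane-1,3-dione
Product: 22 2-[2-(3,4-dimethoxyphenyl)-7-hydroxy-5-methoxy-4-oxo-4H-chromen-8-yl]-3,4-dimethoxybenzoic acid lactone (flavone C7 oxygen to the ring D carboxyl)
Conditions: H2SO4 (cat.), AcOH, 100 °C
Reagents that add atoms: none
Why: Acid-catalysed cyclodehydration of the ortho-hydroxyaryl 1,3-diketone (intramolecular addition of the phenol to the aryl ketone, then loss of water) closes the pyranone ring C, and because the only hydroxyl next to the acyl group is the one beside the biaryl bond the aryl ring can only end up at C8.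

Step 13
Reactants: 22 the pentamethyl ether lactone
Product: 23 2-[2-(3,4-dihydroxyphenyl)-5,7-dihydroxy-4-oxo-4H-chromen-8-yl]-3,4-dihydroxybenzoic acid lactone (flavone C7 oxygen to the ring D carboxyl)
Conditions: BBr3 (10 equiv), CH2Cl2, −78 °C to rt; H2O
Reagents that add atoms: none
Why: Lewis-acid ether cleavage: BBr3 coordinates each methoxy oxygen and bromide removes the methyl group by SN2, which should free all five phenols while the aryl lactone and the pyranone are not attacked.

Step 14
Reactants: 23 the pentahydroxy lactone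
Product: 24 2-[2-(3,4-dihydroxyphenyl)-5,7-dihydroxy-4-oxo-4H-chromen-8-yl]-3,4-dihydroxybenzoic acid (CNP0217349.0)
Conditions: LiOH, THF/H2O (degassed), Ar, 0 °C to rt; 1 M HCl to pH 3, 0 °C
Reagents that add atoms: lithium hydroxide in water (delivers one oxygen), [Li+].[OH-]
Why: Saponification (acyl substitution by hydroxide) of the strained aryl lactone releases the C7 phenoxide and the carboxylate under air-free conditions that protect the catechols, and cold acidification then gives the hydroxy acid without the dehydrating conditions that would re-close the lactone.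

**Compound list**
1 | 5-methoxyresorcinol | COc1cc(O)cc(O)c1 | starting material
2 | 1-methoxy-3,5-bis(methoxymethoxy)benzene | COCOc1cc(OC)cc(OCOC)c1 | intermediate
3 | [4-methoxy-2,6-bis(methoxymethoxy)phenyl]lithium | [Li]c1c(OCOC)cc(OC)cc1OCOC | intermediate
4 | 4-methoxy-2,6-bis(methoxymethoxy)benzaldehyde | COCOc1cc(OC)cc(OCOC)c1C=O | intermediate
5 | dimethyl (1-diazo-2-oxopropyl)phosphonate | CC(=O)C(=[N+]=[N-])P(=O)(OC)OC | starting material
6 | dimethyl (1-methoxy-2-oxopropyl)phosphonate (racemic) | COC(C(C)=O)P(=O)(OC)OC | intermediate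
7 | sodium enolate of 6 | COC(=C(C)[O-])P(=O)(OC)OC.[Na+] | intermediate
8 | (Z)-3-methoxy-4-[4-methoxy-2,6-bis(methoxymethoxy)phenyl]but-3-en-2-one | COCOc1cc(OC)cc(OCOC)c1/C=C(\OC)C(C)=O | intermediate
9 | tert-butyl{[(3Z)-3-methoxy-4-(4-methoxy-2,6-bis(methoxymethoxy)phenyl)buta-1,3-dien-2-yl]oxy}dimethylsilane | COCOc1cc(OC)cc(OCOC)c1/C=C(\OC)C(=C)O[Si](C)(C)C(C)(C)C | intermediate
10 | methyl propiolate | C#CC(=O)OC | starting material
11 | methyl 4-[(tert-butyldimethylsilyl)oxy]-5-methoxy-6-[4-methoxy-2,6-bis(methoxymethoxy)phenyl]cyclohexa-1,4-diene-1-carboxylate (racemic) | COC(=O)C1=CCC(O[Si](C)(C)C(C)(C)C)=C(OC)C1c1c(OCOC)cc(OC)cc1OCOC | intermediate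
12 | methyl 4-[(tert-butyldimethylsilyl)oxy]-3-methoxy-2-[4-methoxy-2,6-bis(methoxymethoxy)phenyl]benzoate | COC(=O)c1ccc(O[Si](C)(C)C(C)(C)C)c(OC)c1-c1c(OCOC)cc(OC)cc1OCOC | intermediate
13 | caesium 2-methoxy-4-(methoxycarbonyl)-3-[4-methoxy-2,6-bis(methoxymethoxy)phenyl]phenoxide | COC(=O)c1ccc([O-])c(OC)c1-c1c(OCOC)cc(OC)cc1OCOC.[Cs+] | intermediate
14 | methyl 3,4-dimethoxy-2-[4-methoxy-2,6-bis(methoxymethoxy)phenyl]benzoate | COC(=O)c1ccc(OC)c(OC)c1-c1c(OCOC)cc(OC)cc1OCOC | intermediate
15 | methyl 2-(2,6-dihydroxy-4-methoxyphenyl)-3,4-dimethoxybenzoate | COC(=O)c1ccc(OC)c(OC)c1-c1c(O)cc(OC)cc1O | intermediate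
16 | 1-hydroxy-3,9,10-trimethoxy-6H-benzo[c]chromen-6-one | O=C1Oc2cc(OC)cc(O)c2-c2c1ccc(OC)c2OC | intermediate
17 | difluoroboron chelate of 18 (phenol oxygen and acetyl oxygen on boron) | O=C1Oc2cc(OC)c3c(c2-c2c1ccc(OC)c2OC)O[B-](F)(F)[O+]=C3C | intermediate
18 | 2-acetyl-1-hydroxy-3,9,10-trimethoxy-6H-benzo[c]chromen-6-one | O=C1Oc2cc(OC)c(C(C)=O)c(O)c2-c2c1ccc(OC)c2OC | intermediate
19 | 3,4-dimethoxybenzoyl chloride | COc1ccc(C(Cl)=O)cc1OC | starting material
20 | dilithium phenoxide–enolate of 18 | O=C1Oc2cc(OC)c(C(=C)[O-])c([O-])c2-c2c1ccc(OC)c2OC.[Li+].[Li+] | intermediate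
21 | 1-(3,4-dimethoxyphenyl)-3-(1-hydroxy-3,9,10-trimethoxy-6-oxo-6H-benzo[c]chromen-2-yl)propane-1,3-dione | O=C1Oc2cc(OC)c(C(=O)CC(=O)c3ccc(OC)c(OC)c3)c(O)c2-c2c1ccc(OC)c2OC | intermediate
22 | 2-[2-(3,4-dimethoxyphenyl)-7-hydroxy-5-methoxy-4-oxo-4H-chromen-8-yl]-3,4-dimethoxybenzoic acid lactone (C7 oxygen to carboxyl) | O=C1Oc2cc(OC)c3c(=O)cc(-c4ccc(OC)c(OC)c4)oc3c2-c2c1ccc(OC)c2OC | intermediate
23 | 2-[2-(3,4-dihydroxyphenyl)-5,7-dihydroxy-4-oxo-4H-chromen-8-yl]-3,4-dihydroxybenzoic acid lactone (C7 oxygen to carboxyl) | O=C1Oc2cc(O)c3c(=O)cc(-c4ccc(O)c(O)c4)oc3c2-c2c1ccc(O)c2O | intermediate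
24 | 2-[2-(3,4-dihydroxyphenyl)-5,7-dihydroxy-4-oxo-4H-chromen-8-yl]-3,4-dihydroxybenzoic acid (CNP0217349.0) | O=C(O)c1ccc(O)c(O)c1-c1c(O)cc(O)c2c(=O)cc(-c3ccc(O)c(O)c3)oc12 | target

**Step count and risks**

Total step count: 14. Longest linear sequence: 13 (steps 1, 2 and 4 to 14; step 3 prepares phosphonate 6).

Steps most likely to fail:

1. Step 6. The aryl group, twisted out of the diene plane by its two ortho OMOM groups, may shield the diene terminus so that cycloaddition becomes slower than hydrolysis or oligomerisation of the silyl enol ether, and the 2-methoxy group may erode the regiocontrol. Fallback: the biaryl bond is made directly by Suzuki–Miyaura coupling. It sets out from 2: lithiation as in step 2 (through 3), quenching with B(OMe)3 and mild hydrolysis would give [4-methoxy-2,6-bis(methoxymethoxy)phenyl]boronic acid F1. This is coupled with methyl 2-bromo-3,4-dimethoxybenzoate F2 (from 2-bromo-3,4-dimethoxybenzoic acid, MeI, K2CO3, DMF) using Pd(OAc)2, 2-dicyclohexylphosphino-2',6'-dimethoxybiphenyl and K3PO4 in PhMe/H2O at 100 °C. The product is 14, where the route is rejoined at step 9.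

2. Step 10. Acylation may take place at the carbon para to the phenol (between the methoxy group and the lactone oxygen), or the reaction may stop at the O-acetate. A mis-sited acetyl group is still on the right ring, since opening the lactone gives the same open-chain diol either way, but a cleaner alternative brings in the three carbons of ring C through the phenol oxygen. Fallback: it sets out from 16. Conjugate addition of its phenoxide (K2CO3, DMF, 60 °C) to tert-butyl 3-(3,4-dimethoxyphenyl)prop-2-ynoate F3 (from 4-ethynyl-1,2-dimethoxybenzene, n-BuLi, then di-tert-butyl dicarbonate) would give tert-butyl 3-(3,4-dimethoxyphenyl)-3-[(3,9,10-trimethoxy-6-oxo-6H-benzo[c]chromen-1-yl)oxy]prop-2-enoate F4 as an E/Z mixture. CF3CO2H in CH2Cl2 removes the tert-butyl group to give 3-(3,4-dimethoxyphenyl)-3-[(3,9,10-trimethoxy-6-oxo-6H-benzo[c]chromen-1-yl)oxy]prop-2-enoic acid F5. P2O5 in MeSO3H at 60 °C then closes ring C by intramolecular Friedel–Crafts acylation at the only free position ortho to the ether oxygen. The product is 22, so steps 10 to 12 are bypassed and the route is rejoined at step 13.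

3. Step 11. The enolate or the amide base may attack the strained lactone carbonyl of a second molecule, and aroylation in the crowded bay region may be slow. Fallback: a chalcone route in which the lactone is allowed to open. It sets out from 18. Claisen–Schmidt condensation with 3,4-dimethoxybenzaldehyde (KOH, EtOH/H2O, rt, the lactone being saponified at the same time) and acidification would give 2-{3-[(E)-3-(3,4-dimethoxyphenyl)prop-2-enoyl]-2,6-dihydroxy-4-methoxyphenyl}-3,4-dimethoxybenzoic acid F6, in which only one hydroxyl is ortho to the enone. Oxidative cyclisation with catalytic I2 in DMSO at 120 °C would give 2-[2-(3,4-dimethoxyphenyl)-7-hydroxy-5-methoxy-4-oxo-4H-chromen-8-yl]-3,4-dimethoxybenzoic acid F7. TsOH in PhMe at reflux re-closes the lactone to 22, where the route is rejoined at step 13.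

Further compounds
F1 | step 6 | [4-methoxy-2,6-bis(methoxymethoxy)phenyl]boronic acid | COCOc1cc(OC)cc(OCOC)c1B(O)O
F2 | step 6 | methyl 2-bromo-3,4-dimethoxybenzoate | COC(=O)c1ccc(OC)c(OC)c1Br
F3 | step 10 | tert-butyl 3-(3,4-dimethoxyphenyl)prop-2-ynoate | COc1ccc(C#CC(=O)OC(C)(C)C)cc1OC
F4 | step 10 | tert-butyl 3-(3,4-dimethoxyphenyl)-3-[(3,9,10-trimethoxy-6-oxo-6H-benzo[c]chromen-1-yl)oxy]prop-2-enoate (E/Z mixture) | O=C1Oc2cc(OC)cc(OC(=CC(=O)OC(C)(C)C)c3ccc(OC)c(OC)c3)c2-c2c1ccc(OC)c2OC
F5 | step 10 | 3-(3,4-dimethoxyphenyl)-3-[(3,9,10-trimethoxy-6-oxo-6H-benzo[c]chromen-1-yl)oxy]prop-2-enoic acid (E/Z mixture) | O=C1Oc2cc(OC)cc(OC(=CC(=O)O)c3ccc(OC)c(OC)c3)c2-c2c1ccc(OC)c2OC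
F6 | step 11 | 2-{3-[(E)-3-(3,4-dimethoxyphenyl)prop-2-enoyl]-2,6-dihydroxy-4-methoxyphenyl}-3,4-dimethoxybenzoic acid | OC(=O)c1ccc(OC)c(OC)c1-c1c(O)cc(OC)c(C(=O)/C=C/c2ccc(OC)c(OC)c2)c1O
F7 | step 11 | 2-[2-(3,4-dimethoxyphenyl)-7-hydroxy-5-methoxy-4-oxo-4H-chromen-8-yl]-3,4-dimethoxybenzoic acid | OC(=O)c1ccc(OC)c(OC)c1-c1c(O)cc(OC)c2c(=O)cc(-c3ccc(OC)c(OC)c3)oc12
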